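## Retrosynthetic overview

1. Cut the ester C–O bond. This gives (S)-20-methyldocosan-1-ol and 2,3-dihydroxybenzoic acid, the latter carried as its bis-benzyl ether (Steglich esterification, then hydrogenolysis).
2. The C23 alcohol comes from its 17-ketone (Wolff–Kishner). The ketone comes from the C15=C16 enone (hydrogenation), and the enone from the β-hydroxy ketone (dehydration).
3. The key C15–C16 bond is made by an intermolecular aldol addition. The kinetic lithium enolate of (S)-5-methylheptan-2-one (C16–C22 plus the methyl branch) adds to 15-(benzyloxy)pentadecanal (C1–C15).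
4. The ketone comes from (S)-2-methylbutan-1-ol and ethyl acetoacetate. The aldehyde comes from ω-pentadecalactone.
5. No ring is formed. The benzene ring is bought with 2,3-dihydroxybenzoic acid, and the only stereocentre is bought with (S)-2-methylbutan-1-ol and never becomes a reacting centre.

Assumption: the target is read as (S)-20-methyldocosyl 2,3-dihydroxybenzoate (19 CH2 groups between the ester oxygen and the stereocentre). Commercial (S)-(−)-2-methylbutan-1-ol of ≥98% ee fixes the ee of the product.

## Route

Step 1
Reactants: 1 (S)-2-methylbutan-1-ol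
Product: 2 (S)-2-methylbutyl 4-methylbenzenesulfonate
Conditions: TsCl (1.2 equiv), pyridine, 0 °C → 4 °C, 16 h
Reagents that add atoms: 4-toluenesulfonyl chloride, Cc1ccc(cc1)S(=O)(=O)Cl
Why: Tosylation of a primary alcohol takes place at oxygen only, so the adjacent stereocentre bought with 1 is untouched.

Step 2
Reactants: 2 (S)-2-methylbutyl 4-methylbenzenesulfonate
Product: 3 (S)-1-iodo-2-methylbutane
Conditions: NaI (3 equiv), acetone, reflux, 12 h
Reagents that add atoms: sodium iodide, [Na+].[I-]
Why: This Finkelstein-type SN2 displacement at the primary CH2 is driven by precipitation of sodium tosylate, and the neighbouring stereocentre is not the reacting carbon and stays S.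

Step 3
Reactants: 3 (S)-1-iodo-2-methylbutane, 4 ethyl acetoacetate
Product: 6 ethyl (2RS,4S)-2-acetyl-4-methylhexanoate, via sodium enolate of ethyl acetoacetate 5 (not isolated)
Conditions: NaOEt (1.4 equiv), 4 (1.5 equiv), EtOH, rt, 30 min; then 3 (1.0 equiv), reflux, 24 h
Reagents that add atoms: none
Why: In this acetoacetic ester synthesis the soft stabilised enolate C-alkylates the primary iodide by SN2 (β-branching only slows it, hence iodide and long reflux), and the new C2 centre forms as an epimer mixture that is erased in step 4.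

Step 4
Reactants: 6 ethyl (2RS,4S)-2-acetyl-4-methylhexanoate
Product: 8 (S)-5-methylheptan-2-one, via beta-keto acid 7 (not isolated)
Conditions: 5% aq NaOH, rt, 6 h; then 50% H2SO4 to pH 1, reflux, 1 h; steam distillation
Reagents that add atoms: none
Why: In this ketonic hydrolysis, saponification with dilute base avoids retro-Claisen cleavage, the β-keto acid loses CO2 through a cyclic six-membered transition state, and the stereocentre ends up γ to the carbonyl and cannot epimerise.

Step 5
Reactants: 9 ω-pentadecalactone (oxacyclohexadecan-2-one)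
Product: 10 methyl 15-hydroxypentadecanoate
Conditions: MeOH, H2SO4 (cat.), reflux, 12 h
Reagents that add atoms: methanol, CO
Why: Acid-catalysed transesterification (methanolysis) in a large excess of methanol opens the macrolactone completely to the hydroxy ester.

Step 6
Reactants: 10 methyl 15-hydroxypentadecanoate
Product: 11 methyl 15-(benzyloxy)pentadecanoate
Conditions: BnOC(=NH)CCl3 (1.5 equiv), TfOH (5 mol %), CH2Cl2–cyclohexane 1:2, 0 °C → rt, 4 h
Reagents that add atoms: benzyl 2,2,2-trichloroacetimidate, ClC(Cl)(Cl)C(=N)OCc1ccccc1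
Why: Acid-catalysed trichloroacetimidate O-benzylation needs no base, so the methyl ester is neither hydrolysed nor enolised.

Step 7
Reactants: 11 methyl 15-(benzyloxy)pentadecanoate
Product: 12 15-(benzyloxy)pentadecan-1-ol
Conditions: LiAlH4 (1.0 equiv), THF, 0 °C → rt, 2 h; Fieser work-up
Reagents that add atoms: none
Why: LiAlH4 hydride reduction takes the ester cleanly to the primary alcohol while the benzyl ether is inert, which avoids the over-reduction risk of a direct DIBAL-H stop at the aldehyde.

Step 8
Reactants: 12 15-(benzyloxy)pentadecan-1-ol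
Product: 13 15-(benzyloxy)pentadecanal
Conditions: TEMPO (10 mol %), PhI(OAc)2 (1.1 equiv), CH2Cl2, rt, 3 h
Reagents that add atoms: none
Why: The TEMPO/PhI(OAc)2 oxoammonium oxidation stops at the aldehyde in anhydrous CH2Cl2 and leaves the benzyl ether alone.

Step 9 (key step)
Reactants: 8 (S)-5-methylheptan-2-one, 13 15-(benzyloxy)pentadecanal
Product: 15 (3S,8RS)-22-(benzyloxy)-8-hydroxy-3-methyldocosan-6-one, via kinetic lithium enolate 14 (not isolated)
Conditions: LDA (1.25 equiv, commercial solution), THF, −78 °C; 8 (1.2 equiv) added dropwise, 45 min; 13 (1.0 equiv) in THF, −78 °C, 45 min; AcOH/THF quench at −78 °C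
Reagents that add atoms: none
Why: In this directed crossed aldol addition, irreversible deprotonation by a slight excess of LDA at −78 °C takes the less hindered CH3 proton, the preformed enolate adds to the aldehyde faster than it transfers protons, the new C8 carbinol centre forms without control as about a 1:1 epimer mixture that is erased in step 10, and the C3 centre is too remote to epimerise.

Step 10
Reactants: 15 (3S,8RS)-22-(benzyloxy)-8-hydroxy-3-methyldocosan-6-one
Product: 17 (3S,7E)-22-(benzyloxy)-3-methyldocos-7-en-6-one, via beta-mesyloxy ketone 16 (not isolated)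
Conditions: MsCl (1.5 equiv), Et3N (4 equiv), CH2Cl2, 0 °C → rt, 3 h
Reagents that add atoms: none
Why: Mesylation followed by E1cB elimination through the ketone enolate converts both carbinol epimers into the conjugated (E)-enone and removes the uncontrolled centre.

Step 11
Reactants: 17 (3S,7E)-22-(benzyloxy)-3-methyldocos-7-en-6-one
Product: 19 (S)-22-hydroxy-3-methyldocosan-6-one, via saturated benzyl ether 18 (not isolated)
Conditions: H2 (1 atm), 10% Pd/C, EtOH–EtOAc 1:1, rt → 40 °C, 16 h
Reagents that add atoms: none
Why: Catalytic hydrogenation saturates the enone C=C first and hydrogenolysis then cleaves the benzyl ether, while an aliphatic ketone is not reduced over Pd/C at 1 atm.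

Step 12
Reactants: 19 (S)-22-hydroxy-3-methyldocosan-6-one
Product: 21 (S)-20-methyldocosan-1-ol, via hydrazone 20 (not isolated)
Conditions: N2H4·H2O (6 equiv), KOH (4 equiv), diethylene glycol, 130 °C, 2 h; distil off H2O/N2H4; 200 °C, 4 h
Reagents that add atoms: none
Why: The Wolff–Kishner reduction in its Huang-Minlon form is the standard deoxygenation of unhindered long-chain ketones, tolerates a free primary alcohol, and cannot reach the stereocentre, which is γ to the carbonyl.

Step 13
Reactants: 22 2,3-dihydroxybenzoic acid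
Product: 23 benzyl 2,3-bis(benzyloxy)benzoate
Conditions: BnBr (3.5 equiv), K2CO3 (4 equiv), DMF, 60 °C, 16 h
Reagents that add atoms: benzyl bromide, BrCc1ccccc1
Why: Exhaustive Williamson-type O-alkylation benzylates both phenoxides and the carboxylate in one operation.

Step 14
Reactants: 23 benzyl 2,3-bis(benzyloxy)benzoate
Product: 24 2,3-bis(benzyloxy)benzoic acid
Conditions: 2 M aq NaOH, MeOH–THF, reflux, 4 h; then 2 M HCl to pH 2
Reagents that add atoms: sodium hydroxide, [Na+].[OH-]
Why: Saponification (BAc2) cleaves only the benzyl ester because aryl benzyl ethers are inert to hydroxide.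

Step 15
Reactants: 21 (S)-20-methyldocosan-1-ol, 24 2,3-bis(benzyloxy)benzoic acid
Product: 26 (S)-20-methyldocosyl 2,3-bis(benzyloxy)benzoate, via O-acylisourea 25 (not isolated)
Conditions: DCC (1.2 equiv), DMAP (0.2 equiv), CH2Cl2, 0 °C → rt, 16 h
Reagents that add atoms: none
Why: In this Steglich esterification, DMAP-catalysed acyl transfer from the O-acylisourea to an unhindered primary alcohol is fast, and with the catechol masked no phenol can compete as a nucleophile.

Step 16
Reactants: 26 (S)-20-methyldocosyl 2,3-bis(benzyloxy)benzoate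
Product: 27 gentiside B, (S)-20-methyldocosyl 2,3-dihydroxybenzoate
Conditions: H2 (1 atm), 10% Pd/C, EtOAc–THF 1:1, rt, 6 h
Reagents that add atoms: none
Why: Catalytic hydrogenolysis removes both aryl benzyl ethers (in no fixed order) under neutral conditions that leave the alkyl ester, the arene and the remote stereocentre unchanged.

## Compound list

1 | (S)-2-methylbutan-1-ol | CC[C@H](C)CO | starting material
2 | (S)-2-methylbutyl 4-methylbenzenesulfonate | CC[C@H](C)COS(=O)(=O)c1ccc(C)cc1 | intermediate
3 | (S)-1-iodo-2-methylbutane | CC[C@H](C)CI | intermediate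
4 | ethyl acetoacetate | CCOC(=O)CC(C)=O | starting material
5 | sodium enolate of ethyl acetoacetate (not isolated) | CCOC(=O)C=C(C)[O-].[Na+] | intermediate
6 | ethyl (2RS,4S)-2-acetyl-4-methylhexanoate | CC[C@H](C)CC(C(C)=O)C(=O)OCC | intermediate
7 | (2RS,4S)-2-acetyl-4-methylhexanoic acid, the beta-keto acid (not isolated) | CC[C@H](C)CC(C(C)=O)C(=O)O | intermediate
8 | (S)-5-methylheptan-2-one | CC[C@H](C)CCC(C)=O | intermediate
9 | ω-pentadecalactone (oxacyclohexadecan-2-one) | O=C1CCCCCCCCCCCCCCO1 | starting material
10 | methyl 15-hydroxypentadecanoate | COC(=O)CCCCCCCCCCCCCCO | intermediate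
11 | methyl 15-(benzyloxy)pentadecanoate | COC(=O)CCCCCCCCCCCCCCOCc1ccccc1 | intermediate
12 | 15-(benzyloxy)pentadecan-1-ol | OCCCCCCCCCCCCCCCOCc1ccccc1 | intermediate
13 | 15-(benzyloxy)pentadecanal | O=CCCCCCCCCCCCCCCOCc1ccccc1 | intermediate
14 | lithium (S)-5-methylhept-1-en-2-olate, the kinetic lithium enolate (not isolated) | CC[C@H](C)CCC(=C)O[Li] | intermediate
15 | (3S,8RS)-22-(benzyloxy)-8-hydroxy-3-methyldocosan-6-one | CC[C@H](C)CCC(=O)CC(O)CCCCCCCCCCCCCCOCc1ccccc1 | intermediate
16 | (3S,8RS)-22-(benzyloxy)-3-methyl-6-oxodocosan-8-yl methanesulfonate (not isolated) | CC[C@H](C)CCC(=O)CC(OS(C)(=O)=O)CCCCCCCCCCCCCCOCc1ccccc1 | intermediate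
17 | (3S,7E)-22-(benzyloxy)-3-methyldocos-7-en-6-one | CC[C@H](C)CCC(=O)/C=C/CCCCCCCCCCCCCCOCc1ccccc1 | intermediate
18 | (S)-22-(benzyloxy)-3-methyldocosan-6-one (not isolated) | CC[C@H](C)CCC(=O)CCCCCCCCCCCCCCCCOCc1ccccc1 | intermediate
19 | (S)-22-hydroxy-3-methyldocosan-6-one | CC[C@H](C)CCC(=O)CCCCCCCCCCCCCCCCO | intermediate
20 | (S)-22-hydroxy-3-methyldocosan-6-one hydrazone (not isolated) | CC[C@H](C)CCC(=NN)CCCCCCCCCCCCCCCCO | intermediate
21 | (S)-20-methyldocosan-1-ol | CC[C@H](C)CCCCCCCCCCCCCCCCCCCO | intermediate
22 | 2,3-dihydroxybenzoic acid | O=C(O)c1cccc(O)c1O | starting material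
23 | benzyl 2,3-bis(benzyloxy)benzoate | O=C(OCc1ccccc1)c1cccc(OCc2ccccc2)c1OCc1ccccc1 | intermediate
24 | 2,3-bis(benzyloxy)benzoic acid | O=C(O)c1cccc(OCc2ccccc2)c1OCc1ccccc1 | intermediate
25 | O-[2,3-bis(benzyloxy)benzoyl]-N,N'-dicyclohexylisourea (not isolated) | O=C(OC(=NC1CCCCC1)NC1CCCCC1)c1cccc(OCc2ccccc2)c1OCc1ccccc1 | intermediate
26 | (S)-20-methyldocosyl 2,3-bis(benzyloxy)benzoate | CC[C@H](C)CCCCCCCCCCCCCCCCCCCOC(=O)c1cccc(OCc2ccccc2)c1OCc1ccccc1 | intermediate
27 | gentiside B, (S)-20-methyldocosyl 2,3-dihydroxybenzoate | CC[C@H](C)CCCCCCCCCCCCCCCCCCCOC(=O)c1cccc(O)c1O | target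

## Step count and risks

Total step count: 16.
Longest linear sequence: 10 steps. This is steps 1–4, 9–12, 15 and 16 from 1, and the same length for steps 5–8, 9–12, 15 and 16 from 9.

**Step 9 (aldol).**
- Risks: some deprotonation may occur at C3 instead of CH3. Proton transfer to the enolate from the enolisable aldehyde is possible. Compound 13 may be poorly soluble at −78 °C, and retro-aldol cleavage can occur on work-up.
- The fallback sets out from 8 and comes back at 15.
- Compound 8 is condensed with 1,1-dimethylhydrazine (EtOH, cat. AcOH, reflux) to give (S)-5-methylheptan-2-one N,N-dimethylhydrazone F1.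
- n-BuLi in THF (−78 → 0 °C) metallates this hydrazone at the less substituted CH3 carbon. This gives lithiated (S)-5-methylheptan-2-one N,N-dimethylhydrazone F2, which is used in the flask.
- The azaenolate adds to 13 at −78 °C in an aldol-type addition, giving (3S,8RS)-22-(benzyloxy)-8-hydroxy-3-methyldocosan-6-one N,N-dimethylhydrazone F3.
- Buffered aqueous CuCl2 in THF hydrolyses the C=N bond and returns 15. Any enone formed on the way converges in step 10.

**Step 3 (alkylation).**
- Risks: SN2 at the β-branched primary carbon is slow, so E2, ether formation and incomplete conversion can lower the yield of a volatile product.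
- The fallback sets out from 3 and comes back at 8, bypassing 6. It reverses the polarity of the chiral piece.
- Mg in Et2O turns 3 into (S)-2-methylbutylmagnesium iodide F4.
- F4 opens racemic propylene oxide at its CH2 terminus under CuI catalysis (10 mol %, THF, −30 → 0 °C) to give (2RS,5S)-5-methylheptan-2-ol F5.
- Oxidation of the secondary alcohol (NaOCl, AcOH, 0 °C) erases the carbinol centre and returns 8.

**Step 12 (Wolff–Kishner).**
- Risks: at 200 °C in strong base, azine formation, incomplete reduction or foaming of the waxy substrate can occur.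
- The fallback sets out from 19 and comes back at 21.
- Ethane-1,2-dithiol and BF3·OEt2 in CH2Cl2 (0 °C → rt) convert the ketone into 16-{2-[(3S)-3-methylpentyl]-1,3-dithiolan-2-yl}hexadecan-1-ol F6.
- Raney nickel in refluxing EtOH (Mozingo desulfurisation) replaces both C–S bonds by C–H under neutral conditions and gives 21.

## Further compounds

F1 | step 9 | (S)-5-methylheptan-2-one N,N-dimethylhydrazone | CC[C@H](C)CCC(C)=NN(C)C
F2 | step 9 | lithiated (S)-5-methylheptan-2-one N,N-dimethylhydrazone | CC[C@H](C)CCC(=C)N([Li])N(C)C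
F3 | step 9 | (3S,8RS)-22-(benzyloxy)-8-hydroxy-3-methyldocosan-6-one N,N-dimethylhydrazone | CC[C@H](C)CCC(CC(O)CCCCCCCCCCCCCCOCc1ccccc1)=NN(C)C
F4 | step 3 | (S)-2-methylbutylmagnesium iodide | CC[C@H](C)C[Mg]I
F5 | step 3 | (2RS,5S)-5-methylheptan-2-ol | CC[C@H](C)CCC(C)O
F6 | step 12 | 16-{2-[(3S)-3-methylpentyl]-1,3-dithiolan-2-yl}hexadecan-1-ol | CC[C@H](C)CCC1(CCCCCCCCCCCCCCCCO)SCCS1
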